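**Retrosynthetic overview**

1. Target ⇒ its tert-butyl ester ⇒ the C3–acyl bond of the lactone. Carbodiimide/DMAP O-acylation followed by O→C acyl shift joins (R)-4-hydroxy-6-methyl-5,6-dihydropyran-2-one to the side-chain acid.
2. Side-chain acid ⇒ chemoselective oxidative cleavage of a terminal isopropylidene group (the masked acyl carbon) in an anti-aldol ester.
3. Key disconnection, Cα–Cβ of the β-hydroxy acid: D-proline dienamine cross-aldol of a skipped (β,γ-unsaturated) aldehyde with (S)-2-methylbutanal, oxidised in the same flask. This is the new method and sets two stereocentres.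
4. Skipped aldehyde ⇒ Julia–Kocienski E-olefination of (R)-citronellal, made from achiral geranial by organocatalytic transfer hydrogenation (first stereocentre). (S)-2-Methylbutanal ⇐ tiglic acid by asymmetric hydrogenation.
5. Rings: the only ring, the dihydropyranone, is not constructed. It comes from commercial 4-hydroxy-6-methyl-2-pyrone by asymmetric hydrogenation and is attached in the second-to-last step.

Assumption: for the chiral catalysts of steps 1, 6 and 12 the antipode named is taken to give the configuration shown; if the sense of induction is the opposite, the mirror-image catalyst is used.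

**Route**

Step 1
Reactants: 1 geranial, (2E)-3,7-dimethylocta-2,6-dienal
Product: 2 (R)-citronellal, (3R)-3,7-dimethyloct-6-enal
Conditions: Hantzsch ester (diethyl 1,4-dihydro-2,6-dimethylpyridine-3,5-dicarboxylate, 1.1 equiv), morpholinium (R)-TRIP phosphate (10 mol%), THF, rt
Reagents that add atoms: none
Why: Organocatalytic iminium transfer hydrogenation under counteranion-directed catalysis: the chiral phosphate paired with the morpholine-derived iminium ion lets the Hantzsch ester deliver hydride to one face of C3 only, setting the first stereocentre (R, about 90% ee expected) and leaving the remote trisubstituted alkene alone.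

Step 2
Reactants: 3 1-phenyl-1H-tetrazole-5-thiol + 4 3-bromo-1,1-dimethoxypropane
Product: 5 5-[(3,3-dimethoxypropyl)sulfanyl]-1-phenyl-1H-tetrazole
Conditions: K2CO3 (1.5 equiv), acetone, reflux
Reagents that add atoms: none
Why: SN2 S-alkylation of the acidic tetrazole thiol by a primary bromide.

Step 3
Reactants: 5 5-[(3,3-dimethoxypropyl)sulfanyl]-1-phenyl-1H-tetrazole
Product: 7 5-[(3,3-dimethoxypropyl)sulfonyl]-1-phenyl-1H-tetrazole, via sulfoxide 6 (not isolated)
Conditions: 30% H2O2 (5 equiv), (NH4)6Mo7O24·4H2O (10 mol%), MeOH, 0 °C → rt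
Reagents that add atoms: hydrogen peroxide, OO
Why: Molybdate-catalysed peroxide oxidation of the sulfide through the sulfoxide to the sulfone; methanol as solvent keeps the dimethyl acetal intact.

Step 4
Reactants: 2 (R)-citronellal + 7 5-[(3,3-dimethoxypropyl)sulfonyl]-1-phenyl-1H-tetrazole
Product: 8 (3E,6R)-1,1-dimethoxy-6,10-dimethylundeca-3,9-diene
Conditions: 7 (1.2 equiv), KN(SiMe3)2 (1.15 equiv), DME, −60 °C; then 2, −60 °C → rt
Reagents that add atoms: none
Why: Julia–Kocienski olefination: the metalated phenyltetrazolyl sulfone adds to the aldehyde, and Smiles rearrangement with loss of SO2 and tetrazolate gives mainly the E-alkene in DME; the stereocentre of 2 is β to the carbonyl and is not touched.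

Step 5
Reactants: 8 (3E,6R)-1,1-dimethoxy-6,10-dimethylundeca-3,9-diene
Product: 9 (3E,6R)-6,10-dimethylundeca-3,9-dienal
Conditions: 1 M HCl, THF, 0 °C, 1 h; used crude
Reagents that add atoms: water, O
Why: Acid-catalysed acetal hydrolysis; brief contact with dilute acid at 0 °C leaves the skipped E-alkene out of conjugation.

Step 6
Reactants: 10 tiglic acid, (2E)-2-methylbut-2-enoic acid
Product: 11 (2S)-2-methylbutanoic acid
Conditions: H2 (4 atm), Ru(OAc)2[(S)-H8-BINAP] (0.5 mol%), MeOH, 20 °C
Reagents that add atoms: none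
Why: Noyori-type asymmetric hydrogenation of an α,β-unsaturated acid: the carboxylate-bound ruthenium–diphosphine delivers H2 to one alkene face and sets the (S) centre (about 97% ee expected).

Step 7
Reactants: 11 (2S)-2-methylbutanoic acid
Product: 12 (2S)-2-methylbutan-1-ol
Conditions: LiAlH4, Et2O, 0 °C → rt
Reagents that add atoms: none
Why: Hydride reduction of the acid to the primary alcohol; the α-centre is not enolised.

Step 8
Reactants: 12 (2S)-2-methylbutan-1-ol
Product: 13 (2S)-2-methylbutanal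
Conditions: TEMPO (1 mol%), KBr (10 mol%), NaOCl (1.1 equiv), NaHCO3, CH2Cl2/H2O, 0 °C; distilled and used at once
Reagents that add atoms: none
Why: Anelli oxidation (TEMPO/hypochlorite) under buffered two-phase conditions, which gives this α-branched aldehyde without racemisation.

Step 9
Reactants: 9 (3E,6R)-6,10-dimethylundeca-3,9-dienal + 13 (2S)-2-methylbutanal
Product: 15 (2R,3R,4S)-2-[(1E,4R)-4,8-dimethylnona-1,7-dien-1-yl]-3-hydroxy-4-methylhexanoic acid, via β-hydroxy aldehyde 14 (not isolated)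
Conditions: D-proline (20 mol%), DMF, 4 °C, 9 added by syringe pump over 24 h to 13 (3 equiv); excess 13 stripped in vacuo; then t-BuOH/H2O, 2-methylbut-2-ene (30 equiv), NaH2PO4, NaClO2, 0 °C
Reagents that add atoms: sodium chlorite NaClO2, [Na+].[O-]Cl=O
Why: Proposed new method: D-proline should convert the skipped aldehyde 9 into an s-trans 1-amino-1,3-diene (dienamine) whose α-carbon, not the γ-carbon, sits next to the carboxylic acid-activated Si face of 13 in a Houk–List chair, so the new bond forms anti with (2R,3R) configuration (matched with the Felkin preference of 13), and Pinnick oxidation in the same flask turns the sensitive β,γ-unsaturated aldol 14 into acid 15 before the α-centre can epimerise or the alkene move into conjugation; the closest known reactions are the proline-catalysed enamine cross-aldol of simple alkanals with α-branched aldehydes and the α-selective Mannich reactions of proline dienamines.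

Step 10
Reactants: 15 (2R,3R,4S)-2-[(1E,4R)-4,8-dimethylnona-1,7-dien-1-yl]-3-hydroxy-4-methylhexanoic acid
Product: 16 tert-butyl (2R,3R,4S)-2-[(1E,4R)-4,8-dimethylnona-1,7-dien-1-yl]-3-hydroxy-4-methylhexanoate
Conditions: tert-butyl 2,2,2-trichloroacetimidate (2 equiv), CH2Cl2/cyclohexane, rt
Reagents that add atoms: tert-butyl 2,2,2-trichloroacetimidate, CC(C)(C)OC(=N)C(Cl)(Cl)Cl
Why: Acid-selective tert-butyl esterification: the carboxylic acid protonates the imidate and captures the tert-butyl cation, while the hindered secondary alcohol does not react without a Lewis acid.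

Step 11
Reactants: 16 tert-butyl (2R,3R,4S)-2-[(1E,4R)-4,8-dimethylnona-1,7-dien-1-yl]-3-hydroxy-4-methylhexanoate
Product: 19 (4R,6E,8R,9R,10S)-8-(tert-butoxycarbonyl)-9-hydroxy-4,10-dimethyldodec-6-enoic acid, via ozonide 17 (not isolated), via aldehyde 18 (not isolated)
Conditions: O3 (1.0 equiv, Sudan Red 7B end point), CH2Cl2, −78 °C; PPh3, −78 °C → rt; then t-BuOH/H2O, 2-methylbut-2-ene, NaH2PO4, NaClO2, 0 °C → rt
Reagents that add atoms: ozone, [O-][O+]=O; sodium chlorite NaClO2, [Na+].[O-]Cl=O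
Why: Chemoselective ozonolysis followed by Pinnick oxidation: ozone attacks the electron-rich trisubstituted alkene faster than the disubstituted E-alkene that sits next to the ester-bearing carbon, PPh3 reduces the ozonide, and chlorite takes the aldehyde to the acid.

Step 12
Reactants: 20 4-hydroxy-6-methyl-2H-pyran-2-one (triacetic acid lactone)
Product: 21 (6R)-4-hydroxy-6-methyl-5,6-dihydro-2H-pyran-2-one
Conditions: H2 (60 bar), Ru(OAc)2[(S)-MeO-BIPHEP] (1 mol%), HBF4·OEt2 (2 mol%), MeOH, 60 °C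
Reagents that add atoms: none
Why: Asymmetric hydrogenation of the 5,6-double bond of a 4-hydroxy-2-pyrone with a cationic ruthenium–biaryl diphosphine catalyst sets the ring stereocentre (R) and stops at the enolised β-keto lactone.

Step 13
Reactants: 19 (4R,6E,8R,9R,10S)-8-(tert-butoxycarbonyl)-9-hydroxy-4,10-dimethyldodec-6-enoic acid + 21 (6R)-4-hydroxy-6-methyl-5,6-dihydro-2H-pyran-2-one
Product: 23 tert-butyl (2R,3R,4S)-3-hydroxy-2-{(1E,4R)-7-[(6R)-4-hydroxy-6-methyl-2-oxo-5,6-dihydro-2H-pyran-3-yl]-4-methyl-7-oxohept-1-en-1-yl}-4-methylhexanoate, via enol ester 22 (not isolated)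
Conditions: N,N'-dicyclohexylcarbodiimide (1.2 equiv), DMAP (1.2 equiv), 21 (1.2 equiv), CH2Cl2, 0 °C → rt, 16 h
Reagents that add atoms: none
Why: Steglich O-acylation of the acidic enol followed by DMAP-mediated O→C acyl shift (Fries-type rearrangement) to the more stable 3-acyl tricarbonyl; the hindered secondary alcohol is acylated far more slowly than the enol.

Step 14
Reactants: 23 tert-butyl (2R,3R,4S)-3-hydroxy-2-{(1E,4R)-7-[(6R)-4-hydroxy-6-methyl-2-oxo-5,6-dihydro-2H-pyran-3-yl]-4-methyl-7-oxohept-1-en-1-yl}-4-methylhexanoate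
Product: 24 (2R,3R,4S)-3-hydroxy-2-{(1E,4R)-7-[(6R)-4-hydroxy-6-methyl-2-oxo-5,6-dihydro-2H-pyran-3-yl]-4-methyl-7-oxohept-1-en-1-yl}-4-methylhexanoic acid (target)
Conditions: TFA/CH2Cl2 (1:4), 0 °C → rt
Reagents that add atoms: none
Why: Acidolysis of the tert-butyl ester with loss of isobutene; no stereocentre is touched and the acyl-dihydropyranone is acid-stable.

**Compound list**

1 | geranial, (2E)-3,7-dimethylocta-2,6-dienal | CC(C)=CCC/C(C)=C/C=O | starting material
2 | (R)-citronellal, (3R)-3,7-dimethyloct-6-enal | O=CC[C@H](C)CCC=C(C)C | intermediate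
3 | 1-phenyl-1H-tetrazole-5-thiol | SC1=NN=NN1c1ccccc1 | starting material
4 | 3-bromo-1,1-dimethoxypropane | COC(OC)CCBr | starting material
5 | 5-[(3,3-dimethoxypropyl)sulfanyl]-1-phenyl-1H-tetrazole | COC(OC)CCSC1=NN=NN1c1ccccc1 | intermediate
6 | 5-[(3,3-dimethoxypropyl)sulfinyl]-1-phenyl-1H-tetrazole (racemic at sulfur) | COC(OC)CCS(=O)C1=NN=NN1c1ccccc1 | intermediate (not isolated)
7 | 5-[(3,3-dimethoxypropyl)sulfonyl]-1-phenyl-1H-tetrazole | COC(OC)CCS(=O)(=O)C1=NN=NN1c1ccccc1 | intermediate
8 | (3E,6R)-1,1-dimethoxy-6,10-dimethylundeca-3,9-diene | COC(OC)C/C=C/C[C@H](C)CCC=C(C)C | intermediate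
9 | (3E,6R)-6,10-dimethylundeca-3,9-dienal | O=CC/C=C/C[C@H](C)CCC=C(C)C | intermediate
10 | tiglic acid, (2E)-2-methylbut-2-enoic acid | C/C=C(\C)C(=O)O | starting material
11 | (2S)-2-methylbutanoic acid | CC[C@H](C)C(=O)O | intermediate
12 | (2S)-2-methylbutan-1-ol | CC[C@H](C)CO | intermediate
13 | (2S)-2-methylbutanal | CC[C@H](C)C=O | intermediate
14 | (2R,3R,4S)-2-[(1E,4R)-4,8-dimethylnona-1,7-dien-1-yl]-3-hydroxy-4-methylhexanal | CC[C@H](C)[C@@H](O)[C@@H](/C=C/C[C@H](C)CCC=C(C)C)C=O | intermediate (not isolated)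
15 | (2R,3R,4S)-2-[(1E,4R)-4,8-dimethylnona-1,7-dien-1-yl]-3-hydroxy-4-methylhexanoic acid | CC[C@H](C)[C@@H](O)[C@@H](/C=C/C[C@H](C)CCC=C(C)C)C(=O)O | intermediate
16 | tert-butyl (2R,3R,4S)-2-[(1E,4R)-4,8-dimethylnona-1,7-dien-1-yl]-3-hydroxy-4-methylhexanoate | CC[C@H](C)[C@@H](O)[C@@H](/C=C/C[C@H](C)CCC=C(C)C)C(=O)OC(C)(C)C | intermediate
17 | tert-butyl (2R,3R,4S)-2-[(1E,4R)-6-(5,5-dimethyl-1,2,4-trioxolan-3-yl)-4-methylhex-1-en-1-yl]-3-hydroxy-4-methylhexanoate (both epimers at the trioxolane carbon) | CC[C@H](C)[C@@H](O)[C@@H](/C=C/C[C@H](C)CCC1OOC(C)(C)O1)C(=O)OC(C)(C)C | intermediate (not isolated)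
18 | tert-butyl (2R,3R,4S)-3-hydroxy-4-methyl-2-[(1E,4R)-4-methyl-7-oxohept-1-en-1-yl]hexanoate | CC[C@H](C)[C@@H](O)[C@@H](/C=C/C[C@H](C)CCC=O)C(=O)OC(C)(C)C | intermediate (not isolated)
19 | (4R,6E,8R,9R,10S)-8-(tert-butoxycarbonyl)-9-hydroxy-4,10-dimethyldodec-6-enoic acid | CC[C@H](C)[C@@H](O)[C@@H](/C=C/C[C@H](C)CCC(=O)O)C(=O)OC(C)(C)C | intermediate
20 | 4-hydroxy-6-methyl-2H-pyran-2-one | CC1=CC(O)=CC(=O)O1 | starting material
21 | (6R)-4-hydroxy-6-methyl-5,6-dihydro-2H-pyran-2-one | C[C@@H]1CC(O)=CC(=O)O1 | intermediate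
22 | (2R)-2-methyl-6-oxo-3,6-dihydro-2H-pyran-4-yl (4R,6E,8R,9R,10S)-8-(tert-butoxycarbonyl)-9-hydroxy-4,10-dimethyldodec-6-enoate | CC[C@H](C)[C@@H](O)[C@@H](/C=C/C[C@H](C)CCC(=O)OC1=CC(=O)O[C@H](C)C1)C(=O)OC(C)(C)C | intermediate (not isolated)
23 | tert-butyl (2R,3R,4S)-3-hydroxy-2-{(1E,4R)-7-[(6R)-4-hydroxy-6-methyl-2-oxo-5,6-dihydro-2H-pyran-3-yl]-4-methyl-7-oxohept-1-en-1-yl}-4-methylhexanoate | CC[C@H](C)[C@@H](O)[C@@H](/C=C/C[C@H](C)CCC(=O)C1=C(O)C[C@@H](C)OC1=O)C(=O)OC(C)(C)C | intermediate
24 | (2R,3R,4S)-3-hydroxy-2-{(1E,4R)-7-[(6R)-4-hydroxy-6-methyl-2-oxo-5,6-dihydro-2H-pyran-3-yl]-4-methyl-7-oxohept-1-en-1-yl}-4-methylhexanoic acid | CC[C@H](C)[C@@H](O)[C@@H](/C=C/C[C@H](C)CCC(=O)C1=C(O)C[C@@H](C)OC1=O)C(=O)O | target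

**Step count**

Total: 14 steps. Longest linear sequence: 9 steps (2, 3, 4, 5, 9, 10, 11, 13, 14, counted from 3 and 4); the line from geranial 1 is 8 steps.

**Steps most likely to fail and their fallbacks**

Step 9, the new dienamine aldol. It can fail through γ-attack, self-aldol of 9, or conjugation of 14 before oxidation. The fallback makes the same bond at the ester oxidation level by known boron aldol chemistry, setting out from 9 and 13. Aldehyde 9 is oxidised (NaClO2, NaH2PO4, 2-methylbut-2-ene) to (3E,6R)-6,10-dimethylundeca-3,9-dienoic acid F1. F1 is esterified with tert-butyl 2,2,2-trichloroacetimidate to tert-butyl (3E,6R)-6,10-dimethylundeca-3,9-dienoate F2. Enolisation of F2 with Cy2BOTf/Et3N (CH2Cl2, −78 °C) gives the E-enol borinate, which adds 13 at the α-carbon through a Zimmerman–Traxler chair to give the anti aldol. This is 16 itself, where the route is rejoined (steps 9 and 10 are replaced). Face selection then rests only on the weak Felkin bias of 13, so the anti-Felkin isomer tert-butyl (2S,3S,4S)-2-[(1E,4R)-4,8-dimethylnona-1,7-dien-1-yl]-3-hydroxy-4-methylhexanoate F3 must be removed by chromatography.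

Step 11, the selective ozonolysis. Ozone may also cut the disubstituted alkene. The fallback sets out from 16 and splits the cleavage into two more selective operations. mCPBA (1.05 equiv, NaHCO3, CH2Cl2, 0 °C) epoxidises only the trisubstituted alkene to tert-butyl (2R,3R,4S)-2-[(1E,4R)-6-(3,3-dimethyloxiran-2-yl)-4-methylhex-1-en-1-yl]-3-hydroxy-4-methylhexanoate F4. H5IO6 (THF/H2O, 0 °C) then cleaves the epoxide to aldehyde 18, where the route is rejoined; 18 is oxidised to 19 with NaClO2 as in step 11.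

Step 4, the Julia–Kocienski olefination. The E/Z ratio may be modest and the isomers of 8 hard to separate. The fallback sets out from 2 and fixes the geometry by trans-reduction of an alkyne. Aldehyde 2 with dimethyl (1-diazo-2-oxopropyl)phosphonate, K2CO3 and MeOH gives (4R)-4,8-dimethylnon-7-en-1-yne F5. n-BuLi followed by ethylene oxide and BF3·OEt2 (THF, −78 °C) gives (6R)-6,10-dimethylundec-9-en-3-yn-1-ol F6. Na in liquid NH3 reduces the alkyne to (3E,6R)-6,10-dimethylundeca-3,9-dien-1-ol F7. Dess–Martin periodinane (NaHCO3, CH2Cl2) then gives 9, where the route is rejoined (steps 2 to 5 are replaced).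

**Further compounds**

F1 | step 9 | (3E,6R)-6,10-dimethylundeca-3,9-dienoic acid | OC(=O)C/C=C/C[C@H](C)CCC=C(C)C
F2 | step 9 | tert-butyl (3E,6R)-6,10-dimethylundeca-3,9-dienoate | CC(C)(C)OC(=O)C/C=C/C[C@H](C)CCC=C(C)C
F3 | step 9 | tert-butyl (2S,3S,4S)-2-[(1E,4R)-4,8-dimethylnona-1,7-dien-1-yl]-3-hydroxy-4-methylhexanoate | CC[C@H](C)[C@H](O)[C@H](/C=C/C[C@H](C)CCC=C(C)C)C(=O)OC(C)(C)C
F4 | step 11 | tert-butyl (2R,3R,4S)-2-[(1E,4R)-6-(3,3-dimethyloxiran-2-yl)-4-methylhex-1-en-1-yl]-3-hydroxy-4-methylhexanoate | CC[C@H](C)[C@@H](O)[C@@H](/C=C/C[C@H](C)CCC1OC1(C)C)C(=O)OC(C)(C)C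
F5 | step 4 | (4R)-4,8-dimethylnon-7-en-1-yne | C#CC[C@H](C)CCC=C(C)C
F6 | step 4 | (6R)-6,10-dimethylundec-9-en-3-yn-1-ol | OCCC#CC[C@H](C)CCC=C(C)C
F7 | step 4 | (3E,6R)-6,10-dimethylundeca-3,9-dien-1-ol | OCC/C=C/C[C@H](C)CCC=C(C)C
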